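**Retrosynthetic overview**

- The oxolane ring of the target (O1, C2 with the aryl group, C3 with CH2OH, C4 with the benzyl group, C5H2) is cut at O1–C2 and at C3–C4. This is a formal (3+2) union of an oxirane C–O bond (O1–C5–C4) with a styrene double bond (C2=C3), driven by release of the oxirane strain.
- Feature that makes this possible: the CH2OH oxygen on C3 and the benzylic CH2 carbon on C4 are cis, and both arenes are the same 3,4,5-trimethoxyphenyl group. The target is therefore a half-opened, twofold-symmetric 2,6-diaryl-3,7-dioxabicyclo[3.3.0]octane. An ether bond between these two atoms serves as a temporary tether (ring B), and its carbon is a traceless stereocentre that controls C2, C3 and C4.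
- Ring order in the key step: ring B (tether ring) closes first by 5-exo radical attack of C4 on C3; ring A (the ring of the target) closes second by O1–C2 bond formation at the benzylic centre. Hydrogenolysis of one benzylic C–O bond of the symmetric bicycle then removes the tether and leaves CH2OH and CH2Ar.
- The epoxy ether comes from two molecules of one building block, (E)-3,4,5-trimethoxycinnamyl alcohol. One is epoxidised by Sharpless asymmetric epoxidation, the other opens that oxirane at the benzylic carbon with inversion, and diol-to-oxirane closure moves the oxirane to the chain terminus.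

Key step: step 5

Remark: methyl 3,4,5-trimethoxycinnamate (compound 1) is taken as commercially available; in the SMILES of titanocene species the cyclopentadienyl ligands are written as sigma-bonded C5H5 rings.

Step 1
Reactants: 1 methyl (2E)-3-(3,4,5-trimethoxyphenyl)prop-2-enoate
Product: 2 (2E)-3-(3,4,5-trimethoxyphenyl)prop-2-en-1-ol
Conditions: iBu2AlH (2.5 equiv), CH2Cl2, -78 to 0 °C; aq. KNaC4H4O6 work-up
Reagents that add atoms: none
Why: 1,2-reduction of a conjugated ester to the allylic alcohol by the electrophilic hydride iBu2AlH should leave the E double bond and the aryl ethers untouched; no stereocentre is formed.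

Step 2
Reactants: 2 (2E)-3-(3,4,5-trimethoxyphenyl)prop-2-en-1-ol
Product: 3 [(2S,3S)-3-(3,4,5-trimethoxyphenyl)oxiran-2-yl]methanol
Conditions: Ti(OiPr)4 (10 mol %), L-(+)-diisopropyl tartrate (12 mol %), tBuOOH (2 equiv, in isooctane), 4 Å molecular sieves, CH2Cl2, -20 °C; aq. NaOH/NaCl work-up
Reagents that add atoms: tert-butyl hydroperoxide, CC(C)(C)OO
Why: Sharpless asymmetric epoxidation of an E-disubstituted allylic alcohol, the best substrate class of this reaction, in which the L-(+)-tartrate/titanium template delivers oxygen to one alkene face and sets both oxirane carbons as S; catalytic loading and a non-acidic work-up protect the acid-sensitive aryl oxirane.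

Step 3
Reactants: 3 [(2S,3S)-3-(3,4,5-trimethoxyphenyl)oxiran-2-yl]methanol; 2 (2E)-3-(3,4,5-trimethoxyphenyl)prop-2-en-1-ol
Product: 4 (2S,3R)-3-(3,4,5-trimethoxyphenyl)-3-{[(2E)-3-(3,4,5-trimethoxyphenyl)prop-2-en-1-yl]oxy}propane-1,2-diol
Conditions: 2 (4 equiv) and Ti(OiPr)4 (1.5 equiv), PhMe, iPrOH stripped in vacuo; then 3, PhMe, 25 to 50 °C; aq. tartaric acid work-up, excess 2 recovered
Reagents that add atoms: none
Why: titanium-alkoxide-mediated C3-selective opening of a 2,3-epoxy alcohol, in which the epoxy alkoxide chelates tetravalent titanium and benzylic activation adds to the bias, so that alcohol 2 attacks C3 from the back (SN2, inversion, ether carbon R) while C2 keeps its S configuration; any leakage through a benzylic cation would appear as a separable diastereomer and not as loss of enantiopurity.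

Step 4
Reactants: 4 (2S,3R)-3-(3,4,5-trimethoxyphenyl)-3-{[(2E)-3-(3,4,5-trimethoxyphenyl)prop-2-en-1-yl]oxy}propane-1,2-diol
Product: 6 (2S)-2-[(R)-(3,4,5-trimethoxyphenyl){[(2E)-3-(3,4,5-trimethoxyphenyl)prop-2-en-1-yl]oxy}methyl]oxirane, via primary monotosylate 5 (not isolated)
Conditions: TsCl (1.05 equiv), Bu2SnO (2 mol %), Et3N, CH2Cl2, 0 °C to rt; then K2CO3, MeOH, rt
Reagents that add atoms: none
Why: stannylene-catalysed selective sulfonylation of the primary hydroxyl followed by intramolecular Williamson closure (3-exo-tet) by the secondary alkoxide breaks no bond to a stereocentre, so the oxirane carbon stays S and the ether carbon R.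

Step 5
Reactants: 6 (2S)-2-[(R)-(3,4,5-trimethoxyphenyl){[(2E)-3-(3,4,5-trimethoxyphenyl)prop-2-en-1-yl]oxy}methyl]oxirane
Product: 9 (1S,3aR,4S,6aR)-1,4-bis(3,4,5-trimethoxyphenyl)tetrahydro-1H,3H-furo[3,4-c]furan, via cyclised bis-titanocene species 7 (not isolated), via benzylic iodide 8 (not isolated)
Conditions: Cp2TiCl2 (2.5 equiv), Zn dust, THF, rt; the Cp2TiCl solution is taken off the zinc and added slowly to 6, THF, rt; then I2 (1.2 equiv), rt to 60 °C; aq. Na2S2O3 work-up
Reagents that add atoms: none
Why: Cp2TiCl (trivalent titanium) transfers one electron to the terminal oxirane, whose strained C4–O1 bond opens at the more substituted carbon to the secondary radical at C4 with O1 held on C5 as a tetravalent titanium alkoxide; this radical adds 5-exo-trig to the styrene carbon C3 (C3–C4 bond, ring B), the benzylic radical at C2 is captured by a second Cp2TiCl to give 7, I2 converts the C–Ti bond into the benzylic iodide 8, and the titanium alkoxide O1 displaces iodide through the trimethoxybenzyl cation (5-exo-tet, O1–C2 bond, ring A), so that the whole is a formal (3+2) cycloaddition of the oxirane C–O bond across C2=C3. The closest known reaction type is the titanocene-mediated radical cyclisation of epoxy olefins with iodine-induced radical-to-cation crossover to fused oxolanes. C4 and C3 are set by the tether stereocentre in a chair-like transition state with its aryl group pseudo-equatorial, which places the CH2O–Ti group on C4 trans to that aryl group and cis to the benzylic carbon newly attached at C3; C2 is set by the cis ring fusion, which puts its aryl group on the convex face under the reversible ionisation of 8. The step needs cyclisation to outrun reduction and beta-elimination of the first radical by trivalent titanium, which slow addition of Cp2TiCl and the activated styrene acceptor should secure, and 5-exo over 6-endo closure, which the aryl group on the distal alkene carbon secures. Only the radical product with the cis arrangement at C3/C4 can close the cis-fused bicycle, so the second ring closure also filters out the minor trans isomer.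

Step 6
Reactants: 9 (1S,3aR,4S,6aR)-1,4-bis(3,4,5-trimethoxyphenyl)tetrahydro-1H,3H-furo[3,4-c]furan
Product: 10 [(2S,3R,4R)-2-(3,4,5-trimethoxyphenyl)-4-[(3,4,5-trimethoxyphenyl)methyl]oxolan-3-yl]methanol
Conditions: H2 (1 atm), 10% Pd/C, EtOAc/AcOH, rt; stopped after uptake of one equivalent of H2, recovered 9 recycled
Reagents that add atoms: none
Why: heterogeneous hydrogenolysis of a benzylic C–O bond, in which the two benzylic ether bonds of 9 are related by the twofold axis so that cleavage of either gives 10, and strain release in the cis-fused bicycle plus the statistical factor should make the first cleavage faster than the second; no stereocentre is formed, C2, C3 and C4 are carried over from 9 and the tether stereocentre becomes CH2.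

**Compound list**

1 | methyl (2E)-3-(3,4,5-trimethoxyphenyl)prop-2-enoate | COC(=O)/C=C/c1cc(OC)c(OC)c(OC)c1 | starting material
2 | (2E)-3-(3,4,5-trimethoxyphenyl)prop-2-en-1-ol | OC/C=C/c1cc(OC)c(OC)c(OC)c1 | intermediate
3 | [(2S,3S)-3-(3,4,5-trimethoxyphenyl)oxiran-2-yl]methanol | OC[C@@H]1O[C@H]1c1cc(OC)c(OC)c(OC)c1 | intermediate
4 | (2S,3R)-3-(3,4,5-trimethoxyphenyl)-3-{[(2E)-3-(3,4,5-trimethoxyphenyl)prop-2-en-1-yl]oxy}propane-1,2-diol | OC[C@H](O)[C@H](OC/C=C/c1cc(OC)c(OC)c(OC)c1)c1cc(OC)c(OC)c(OC)c1 | intermediate
5 | (2S,3R)-2-hydroxy-3-(3,4,5-trimethoxyphenyl)-3-{[(2E)-3-(3,4,5-trimethoxyphenyl)prop-2-en-1-yl]oxy}propyl 4-methylbenzenesulfonate (not isolated) | Cc1ccc(cc1)S(=O)(=O)OC[C@H](O)[C@H](OC/C=C/c1cc(OC)c(OC)c(OC)c1)c1cc(OC)c(OC)c(OC)c1 | intermediate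
6 | (2S)-2-[(R)-(3,4,5-trimethoxyphenyl){[(2E)-3-(3,4,5-trimethoxyphenyl)prop-2-en-1-yl]oxy}methyl]oxirane | C1O[C@@H]1[C@H](OC/C=C/c1cc(OC)c(OC)c(OC)c1)c1cc(OC)c(OC)c(OC)c1 | intermediate
7 | cyclised bis-titanocene species: compound 10 with the hydroxyl hydrogen replaced by TiCp2Cl and one hydrogen of the benzylic CH2 replaced by TiCp2Cl (ring stereocentres as in 10, benzylic C–Ti centre not defined; not isolated) | COc1cc(cc(OC)c1OC)C([Ti](Cl)(C2C=CC=C2)C2C=CC=C2)[C@H]1CO[C@H](c2cc(OC)c(OC)c(OC)c2)[C@H]1CO[Ti](Cl)(C1C=CC=C1)C1C=CC=C1 | intermediate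
8 | benzylic iodide: compound 10 with the hydroxyl hydrogen replaced by TiCp2Cl and one hydrogen of the benzylic CH2 replaced by iodine (ring stereocentres as in 10, C–I centre not defined; not isolated) | COc1cc(cc(OC)c1OC)C(I)[C@H]1CO[C@H](c2cc(OC)c(OC)c(OC)c2)[C@H]1CO[Ti](Cl)(C1C=CC=C1)C1C=CC=C1 | intermediate
9 | (1S,3aR,4S,6aR)-1,4-bis(3,4,5-trimethoxyphenyl)tetrahydro-1H,3H-furo[3,4-c]furan | COc1cc(cc(OC)c1OC)[C@H]1OC[C@H]2[C@@H]1CO[C@@H]2c1cc(OC)c(OC)c(OC)c1 | intermediate
10 | [(2S,3R,4R)-2-(3,4,5-trimethoxyphenyl)-4-[(3,4,5-trimethoxyphenyl)methyl]oxolan-3-yl]methanol | COc1cc(C[C@H]2CO[C@H](c3cc(OC)c(OC)c(OC)c3)[C@H]2CO)cc(OC)c1OC | target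

**Totals and risks**

Total step count: 6. Longest linear sequence: 6 steps (1 to 10); compound 2 enters twice (steps 2 and 3).

The three steps most likely to fail:

First, step 5. After the 5-exo closure the benzylic centre may not pass cleanly through the radical-to-cation crossover: loss of HI to a styrene, iodination of an electron-rich ring, or reduction of the first radical before it cyclises could compete with the C–O closure. The fallback sets out from 6 and comes back to the route at 10. The crossover is given up and the same titanocene cyclisation is terminated reductively: Cp2TiCl (from Cp2TiCl2 and Zn, THF, rt) is added slowly to 6 and species 7 is protonated with aq. HCl. This should give 10 directly, because the oxolane closed by the radical step alone (tether ether as ring ether, titanoxymethyl group as CH2OH, benzylic carbon as CH2) is the same compound as 10 by the twofold symmetry of the skeleton. Step 6 is then not needed and no new compound arises (F0).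

Second, step 6. The second benzylic C–O cleavage may keep pace with the first (over-reduction), or the non-phenolic benzylic ether may be cleaved only sluggishly. The fallback sets out from 9 and comes back at 10. Hydrogenolysis is driven to completion (H2, 4 atm, Pd/C, AcOH, cat. HClO4) to the twofold-symmetric (2R,3R)-2,3-bis[(3,4,5-trimethoxyphenyl)methyl]butane-1,4-diol F1. One ring is then re-closed by benzylic oxidative cycloetherification with one equivalent of DDQ (CH2Cl2, solid NaHCO3, 0 °C). Hydride abstraction at either of the two equivalent benzylic CH2 groups gives the trimethoxybenzyl cation, which the 1,5-related hydroxyl should trap 5-exo with the aryl group trans to the neighbouring CH2OH, giving 10.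

Third, step 3. Isopropoxide may be transferred in place of 2, partial ionisation at the electron-rich benzylic carbon may erode the inversion, or conversion with a solid alcohol nucleophile may stay incomplete. The fallback sets out from 3 and comes back at 9. Chelation-controlled opening of the free epoxy alcohol is replaced by opening of the O-silylated oxirane under non-chelating Lewis acid catalysis, and the terminal oxirane is closed from the other end:

- 3 is silylated (TBSCl, imidazole, DMF) to tert-butyl(dimethyl){[(2S,3S)-3-(3,4,5-trimethoxyphenyl)oxiran-2-yl]methoxy}silane F2.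
- Opening with 2 (2 equiv) and catalytic BF3·OEt2 (CH2Cl2, -40 °C) should give, by inversion at the benzylic carbon, (1R,2S)-3-{[tert-butyl(dimethyl)silyl]oxy}-1-(3,4,5-trimethoxyphenyl)-1-{[(2E)-3-(3,4,5-trimethoxyphenyl)prop-2-en-1-yl]oxy}propan-2-ol F3.
- Mesylation (MsCl, Et3N, CH2Cl2) gives (1R,2S)-3-{[tert-butyl(dimethyl)silyl]oxy}-1-(3,4,5-trimethoxyphenyl)-1-{[(2E)-3-(3,4,5-trimethoxyphenyl)prop-2-en-1-yl]oxy}propan-2-yl methanesulfonate F4.
- Bu4NF (THF) removes the silyl group and the primary alkoxide displaces the mesylate with inversion to (2R)-2-[(R)-(3,4,5-trimethoxyphenyl){[(2E)-3-(3,4,5-trimethoxyphenyl)prop-2-en-1-yl]oxy}methyl]oxirane F5, the epimer of 6 at the oxirane carbon.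
- That carbon becomes the planar radical in step 5, so F5 is expected to give 9 under the conditions of step 5.

**Further compounds**

F0 | step 5 | none | none
F1 | step 6 | (2R,3R)-2,3-bis[(3,4,5-trimethoxyphenyl)methyl]butane-1,4-diol | COc1cc(cc(OC)c1OC)C[C@@H](CO)[C@H](CO)Cc1cc(OC)c(OC)c(OC)c1
F2 | step 3 | tert-butyl(dimethyl){[(2S,3S)-3-(3,4,5-trimethoxyphenyl)oxiran-2-yl]methoxy}silane | CC(C)(C)[Si](C)(C)OC[C@@H]1O[C@H]1c1cc(OC)c(OC)c(OC)c1
F3 | step 3 | (1R,2S)-3-{[tert-butyl(dimethyl)silyl]oxy}-1-(3,4,5-trimethoxyphenyl)-1-{[(2E)-3-(3,4,5-trimethoxyphenyl)prop-2-en-1-yl]oxy}propan-2-ol | CC(C)(C)[Si](C)(C)OC[C@H](O)[C@H](OC/C=C/c1cc(OC)c(OC)c(OC)c1)c1cc(OC)c(OC)c(OC)c1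
F4 | step 3 | (1R,2S)-3-{[tert-butyl(dimethyl)silyl]oxy}-1-(3,4,5-trimethoxyphenyl)-1-{[(2E)-3-(3,4,5-trimethoxyphenyl)prop-2-en-1-yl]oxy}propan-2-yl methanesulfonate | CC(C)(C)[Si](C)(C)OC[C@H](OS(C)(=O)=O)[C@H](OC/C=C/c1cc(OC)c(OC)c(OC)c1)c1cc(OC)c(OC)c(OC)c1
F5 | step 3 | (2R)-2-[(R)-(3,4,5-trimethoxyphenyl){[(2E)-3-(3,4,5-trimethoxyphenyl)prop-2-en-1-yl]oxy}methyl]oxirane | C1O[C@H]1[C@H](OC/C=C/c1cc(OC)c(OC)c(OC)c1)c1cc(OC)c(OC)c(OC)c1
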